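## The problem

The target **23** is a 2-chloro-4-hydroxycyclopent-2-enone (ring C8–C12, prostanoid numbering, C1 = ester carbon). C8 carries a chain with three contiguous acetoxy carbons (C5–C7) that ends in the methyl ester, and C12 is a tertiary carbinol bearing the (Z)-oct-2-enyl chain. Five stereocentres have to be set: C5, C6 and C7 on the chain, C8 and C12 on the ring. C7 and C8 are neighbours, so the chain can bias the formation of the ring. C12 is a fully substituted centre next to C8, so the C8 substituent can steer what enters there. The C7 acetate lies β to the C9 ketone and is lost by E1cB elimination with base. The C7 and C12 oxygens are both aldol-related to C9 (retro-aldol), and the C5 oxygen can lactonise onto the C1 ester. The Z olefin, the vinyl chloride and the tertiary allylic alcohol further limit strong acid, electrophiles and hydrogenation, so the acetates and the C9 carbonyl belong at the end. The enabling feature is the four-carbon unit C9–C10–C11–C12, unsaturated in the middle and oxygenated at both ends. Read with the ketone at C12 and a carbinol at C9, it is a furan bonded to a carbinol carbon C8, and C8 with the C5–C7 triol is the terminal carbon and stereotriad of a pentose.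

## Retrosynthesis

**23 ⇒ 22 ⇒ 21.** The three acetyl C–O bonds are cut first, then the three Si–O bonds. Acetates cannot be carried through organometallic steps, and the C7 acetate is a leaving group once C9 is a ketone. Silyl ethers are poor leaving groups and inert to zinc reagents and oxidants, so triol **22** and its tris-silyl ether **21** are the late intermediates. The forward steps need an acidic fluoride source (no basic fluoride) and an acetylation that leaves the tertiary C12 hydroxyl alone.

**21 ⇒ 20 ⇒ 19.** The Z olefin C14=C15 is taken back to the alkyne of **20**, and the C10–Cl bond is cut to give enone **19**. The alkyne allows a linear propargyl/allenyl nucleophile earlier on and resists electrophilic chlorine better than a Z olefin. Chlorination cannot come sooner because C10 is a β-carbon until the carbonyl sits at C9. The forward steps need a nucleophile-triggered α-chlorination of the enone and a semihydrogenation that spares the chloroenone.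

**19 ⇒ 18 ⇒ 15 + 16.** The C9 carbonyl is taken back to the carbinol of diol **18**, and the C12–C13 bond is cut to give ketone **15** and 1-bromooct-2-yne **16**. This is a 1,3-carbonyl transposition. With the ketone at C12, the bulky C8 chain is adjacent and sends the nucleophile to the opposite face, which leaves the C12 hydroxyl cis to the chain as required. An aldol union at C7–C8 would instead have to set C7 and C8 together in an open transition state. The forward addition must be 1,2-selective, give the propargyl (not the allenyl) carbinol, and leave the ester; the oxidation must take the secondary and not the tertiary allylic alcohol.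

**15 ⇒ 14.** The C8–C9 bond is cut and C9–C12 are restored to a furan, giving furylcarbinol **14**. One step then builds the ring, the C8–C9 bond and the trans C8/C9 pair, and the precursor needs no control at C8 because that centre is ionised. The forward reaction has to ionise a carbinol flanked by a silyloxy group and close with the correct sense of conrotation relative to C7.

**14 ⇒ 11 + 12.** The C8–C12 bond is cut to give aldehyde **11** and furan **12** (as 2-lithiofuran **13**). The addition has no stereochemical demand; it only has to prefer the aldehyde over the methyl ester.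

**11 ⇒ 10 ⇒ 9 ⇒ 8 ⇒ 7 ⇒ 4 + 5.** The aldehyde comes from primary alcohol **10**, and this from the fully silylated ester **9**. The C3–C4 bond is then cut through alkene **8** and acid **7** to aldehyde **4** and the three-carbon phosphonium salt **5**. A carboxylate-bearing ylide delivers C1–C3 in one operation; the alkene geometry is irrelevant because it is hydrogenated.

**4 ⇒ 3 ⇒ 2 ⇒ 1.** Aldehyde **4** is per-silylated aldehydo-D-xylose, reached through dithioacetal **3** and **2** from D-xylose **1**. Xylose C2–C4 become C5–C7 unchanged, C1 becomes C4 and C5 becomes C8. The sugar is thus used "end for end", which the dithioacetal makes possible by holding C1 while all four hydroxyls are silylated.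

## Roads not taken

**Alternative 1:** The cut is the C12–O bond. A carboxyl group tethered to C8 (C6 as the acid carbon, C7 as a methylene) in cyclopentenylacetic acid **A1** is made to deliver oxygen to C12. Forward, I2/NaHCO3 forms the iodonium ion of the C11=C12 alkene, the carboxylate opens it at the more substituted C12, and the cis-fused iodolactone **A2** results.
- Merits: the cis ring fusion is obligatory, so C12 follows from C8 with certainty, and the C11 iodide prepares the C10=C11 alkene by elimination.
- Weak points: the tether consumes C6 and C7 as a bare acetic acid unit. The C7 oxygen, both C5 and C6 carbinols and the C1–C5 chain must all be built after the lactone is opened, each under open-chain control next to a sensitive ring. C9 oxidation and chlorination remain to be done as well.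
- Comparison: **A2** fixes C12 more securely than the intermolecular addition to **15** in the chosen plan. Against that, the chosen plan has the C5–C7 triad from D-xylose in place before the ring exists and relies on the adjacent C8 substituent for face selection at C12.

**Alternative 2:** The cut removes C10 from between C9 and C11. The precursor is siloxycyclobutene **A3**, the silyl enol ether of a cyclobutanone comprising C8, C9, C11 and C12. Forward, dichlorocarbene from hot Cl3CCO2Na adds to the C9=C11 enol ether, and the siloxy-dichlorobicyclopentane opens across C9–C11 with loss of silyl chloride to give the 2-chloroenone **A4**.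
- Merits: chlorine, enone and ring arrive together with the regiochemistry fixed by the mechanism, and **A4** is only deprotection and acetylation away from **23**.
- Weak points: **A3** requires a cyclobutanone that already carries the quaternary C12, the whole triol chain and the Z-octenyl group, with C8 and C12 set relative to the chain. Nothing in the target suggests a short way to it. The carbene must also choose the strained enol ether over the Z olefin of the side chain at elevated temperature.
- Comparison: for installing chlorine, **A4** is clearly better than the separate chlorination of **19**. The chosen plan offsets this with a pyridine-triggered chlorination run while the side chain is still an alkyne, and with a ring precursor (**14**) that is one addition away from a sugar aldehyde.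

**Alternative 3:** The cut is the C9–C10 bond. The precursor is the 4-alkynal **A5**, with the aldehyde at C9 on C8 and a silyl-capped C10≡C11 alkyne on the quaternary C12. Forward, [Rh(dppe)]2(BF4)2, a cationic complex of monovalent rhodium, inserts into the aldehyde C–H bond and adds it in the trans sense across the alkyne to give 2-silylcyclopentenone **A6**.
- Merits: the closure is neutral, mild and atom-economic, and the silyl group marks C10 for later exchange to chlorine.
- Weak points: **A5** is an α-branched aldehyde whose C8–H is flanked by two β-oxygen leaving groups (C7 and C12), so it is prone to epimerisation and elimination. C8 and C12 must be set in an open chain. The octynyl alkyne is a second site for the acyl rhodium hydride. Replacing silicon by chlorine on an electron-poor vinylsilane is an additional uncertain step.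
- Comparison: **A6** forms the ring under gentler conditions than hot aqueous Lewis acid, which is an advantage for silyl ethers. The chosen plan counters with silyl ethers robust enough for near-neutral water and with a precursor that contains no epimerisable centre at C8.

Key step: step 10

Remark on the chemistry: prostanoid numbering is used for all intermediates; TBS = tert-butyldimethylsilyl and TBSO its ether; **14** is carried as the mixture of C8 epimers because that centre is ionised in step 10.

## Route

Step 1
Reactants: 1 D-xylose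
Product: 2 D-xylose diethyl dithioacetal
Conditions: EtSH, conc. HCl, 0 °C
Reagents that add atoms: ethanethiol, CCS
Why: Acid-catalysed dithioacetal formation from an aldose opens the sugar to its acyclic form and masks C1 (the future C4); no stereocentre is touched.

Step 2
Reactants: 2 D-xylose diethyl dithioacetal
Product: 3 2,3,4,5-tetrakis-O-TBS-D-xylose diethyl dithioacetal
Conditions: TBSOTf, 2,6-lutidine, CH2Cl2, 0 °C → rt
Reagents that add atoms: tert-butyldimethylsilyl trifluoromethanesulfonate, CC(C)(C)[Si](C)(C)OS(=O)(=O)C(F)(F)F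
Why: Exhaustive silylation with a silyl triflate and a hindered base is standard for contiguous secondary carbinols; the three secondary ethers become the lasting protection of the C5–C7 oxygens.

Step 3
Reactants: 3 2,3,4,5-tetrakis-O-TBS-D-xylose diethyl dithioacetal
Product: 4 2,3,4,5-tetrakis-O-TBS-aldehydo-D-xylose
Conditions: I2, NaHCO3, acetone/H2O, 0 °C
Reagents that add atoms: water, O
Why: Iodine-promoted hydrolysis of a dithioacetal under bicarbonate buffer is mild enough for silyl ethers; the α-silyloxy aldehyde is kept cold and used directly to avoid epimerisation at the future C5.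

Step 4
Reactants: 4 2,3,4,5-tetrakis-O-TBS-aldehydo-D-xylose; 5 (2-carboxyethyl)triphenylphosphonium bromide
Product: 7 (3Z,5S,6R,7R)-5,6,7,8-tetrakis(TBSO)oct-3-enoic acid, via sodium 3-(triphenylphosphoranylidene)propanoate 6 (not isolated)
Conditions: 5, NaN(SiMe3)2 (2 equiv per 5), THF, −78 → 0 °C; then 4, −78 °C → rt; mild acid work-up
Reagents that add atoms: none
Why: Wittig olefination with a carboxylate-bearing non-stabilised ylide, the same reaction type as the carboxyalkyl ylide chain extensions of prostaglandin chemistry; the carboxylate suppresses fragmentation of the β-carboxy ylide. The alkene geometry (mainly Z) is irrelevant, and low temperature limits epimerisation at C5.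

Step 5
Reactants: 7 (3Z,5S,6R,7R)-5,6,7,8-tetrakis(TBSO)oct-3-enoic acid
Product: 8 methyl (3Z,5S,6R,7R)-5,6,7,8-tetrakis(TBSO)oct-3-enoate
Conditions: MeI, K2CO3, DMF, rt
Reagents that add atoms: iodomethane, CI
Why: SN2 alkylation of the carboxylate; any drift of the double bond into conjugation is harmless because the alkene is hydrogenated next.

Step 6
Reactants: 8 methyl (3Z,5S,6R,7R)-5,6,7,8-tetrakis(TBSO)oct-3-enoate
Product: 9 methyl (5S,6R,7R)-5,6,7,8-tetrakis(TBSO)octanoate
Conditions: H2 (1 atm), 10% Pd/C, EtOAc, rt
Reagents that add atoms: none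
Why: Heterogeneous hydrogenation of a disubstituted alkene; silyl ethers and the ester are inert under neutral conditions.

Step 7
Reactants: 9 methyl (5S,6R,7R)-5,6,7,8-tetrakis(TBSO)octanoate
Product: 10 methyl (5S,6R,7R)-8-hydroxy-5,6,7-tris(TBSO)octanoate
Conditions: HF·pyridine, pyridine, THF, 0 °C
Reagents that add atoms: none
Why: Buffered HF·pyridine cleaves the sterically most accessible primary silyl ether well before the three crowded secondary ones.

Step 8
Reactants: 10 methyl (5S,6R,7R)-8-hydroxy-5,6,7-tris(TBSO)octanoate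
Product: 11 methyl (5S,6R,7S)-8-oxo-5,6,7-tris(TBSO)octanoate
Conditions: Dess–Martin periodinane, NaHCO3, CH2Cl2, 0 °C → rt
Reagents that add atoms: none
Why: Dess–Martin oxidation is neutral and non-epimerising for α-silyloxy aldehydes; the change of descriptor at C7 is a priority effect only.

Step 9
Reactants: 11 methyl (5S,6R,7S)-8-oxo-5,6,7-tris(TBSO)octanoate; 12 furan
Product: 14 methyl (5S,6R,7R)-8-(furan-2-yl)-8-hydroxy-5,6,7-tris(TBSO)octanoate (both C8 epimers), via 2-lithiofuran 13 (not isolated)
Conditions: 12, n-BuLi, THF, −78 → 0 °C; then 11, −78 °C; NH4Cl quench at −78 °C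
Reagents that add atoms: none
Why: 1,2-Addition of 2-lithiofuran to an aldehyde, which is much faster than attack on the methyl ester at −78 °C. Both C8 epimers are used, and the cold quench prevents migration of the C7 silyl group to the new alkoxide.

Step 10
Reactants: 14 methyl (5S,6R,7R)-8-(furan-2-yl)-8-hydroxy-5,6,7-tris(TBSO)octanoate (both C8 epimers)
Product: 15 methyl (5S,6R,7R)-5,6,7-tris(TBSO)-7-[(1S,2S)-2-hydroxy-5-oxocyclopent-3-en-1-yl]heptanoate (C12 ketone, C9 hydroxyl trans to the C8 chain)
Conditions: Dy(OTf)3 (10 mol %), t-BuOH/H2O (5:1), 80 °C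
Reagents that add atoms: water, O
Why: Dy(OTf)3 ionises the C8 carbinol of either epimer to the furan-stabilised cation, water adds to the furan at C9, the hemiacetal opens to the 1,4-dioxygenated pentadienyl cation C8–C12–C11–C10–C9, and thermal 4π conrotation joins C8 to C9 before proton loss gives the C12 ketone. The closest known reaction type is the Piancatelli rearrangement of alkyl-substituted 2-furylcarbinols under lanthanide triflate or ZnCl2 catalysis in water, a relative of the Nazarov cyclisation. The five-membered ring C8–C12 closes by 4π-conrotatory electrocyclisation of the pentadienyl cation, all five ring carbons belonging to the cation. C9 is set trans to C8 because the C7 chain and the C9 hydroxyl occupy the two outward positions of the U-shaped cation and conrotation turns them to opposite faces. C8 is set by the sense of conrotation, which the C7 stereocentre has to control: with C7–H eclipsing the C12 oxygen (minimal A(1,3) strain) and the C7–O bond anti to the forming bond (polar Felkin–Anh arrangement), C9 should bond to the face of C8 that gives 15; this is a model, not a precedent. The step needs ionisation to outrun desilylation and a 1,2-hydride shift from C7, which is why the C7 oxygen carries a silyl group (least electron-withdrawing, non-participating) and the medium is kept near neutral. The product must also not isomerise to the 2-substituted 4-hydroxycyclopentenone, so heating is stopped at full conversion and base is avoided in work-up. The two trans diastereomers are expected to be separable, and the C8 configuration would be assigned here before material is carried on.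

Step 11
Reactants: 15 methyl (5S,6R,7R)-5,6,7-tris(TBSO)-7-[(1S,2S)-2-hydroxy-5-oxocyclopent-3-en-1-yl]heptanoate; 16 1-bromooct-2-yne
Product: 18 methyl (5S,6R,7R)-5,6,7-tris(TBSO)-7-[(1S,2S,5S)-2,5-dihydroxy-5-(oct-2-yn-1-yl)cyclopent-3-en-1-yl]heptanoate, via bromo(octa-1,2-dien-3-yl)zinc 17 (not isolated)
Conditions: 16 (excess), Zn dust, THF, 0 °C → rt; aq NH4Cl
Reagents that add atoms: none
Why: Barbier-type propargylation: the allenylzinc form of the reagent adds to the ketone by SE2′ through a cyclic transition state, giving the homopropargylic (oct-2-ynyl) carbinol by 1,2-addition and leaving the ester. C12 is set by attack on the face opposite the bulky adjacent C8 chain, which places the new hydroxyl cis to that chain; the free C9 hydroxyl only consumes one equivalent of reagent.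

Step 12
Reactants: 18 methyl (5S,6R,7R)-5,6,7-tris(TBSO)-7-[(1S,2S,5S)-2,5-dihydroxy-5-(oct-2-yn-1-yl)cyclopent-3-en-1-yl]heptanoate
Product: 19 methyl (5S,6R,7R)-5,6,7-tris(TBSO)-7-[(1S,5S)-5-hydroxy-5-(oct-2-yn-1-yl)-2-oxocyclopent-3-en-1-yl]heptanoate
Conditions: Dess–Martin periodinane, NaHCO3, CH2Cl2, 0 °C
Reagents that add atoms: none
Why: Dess–Martin oxidation takes the secondary allylic C9 alcohol to the enone, while the tertiary C12 alcohol cannot be oxidised and, without a chromium oxidant, is not transposed. This completes the 1,3-carbonyl shift; C8 now sits in its thermodynamically preferred arrangement, trans to the octynyl group.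

Step 13
Reactants: 19 methyl (5S,6R,7R)-5,6,7-tris(TBSO)-7-[(1S,5S)-5-hydroxy-5-(oct-2-yn-1-yl)-2-oxocyclopent-3-en-1-yl]heptanoate
Product: 20 methyl (5S,6R,7R)-5,6,7-tris(TBSO)-7-[(1S,5R)-3-chloro-5-hydroxy-5-(oct-2-yn-1-yl)-2-oxocyclopent-3-en-1-yl]heptanoate
Conditions: PhICl2, pyridine, CH2Cl2, 0 °C → rt
Reagents that add atoms: iodobenzene dichloride, ClI(Cl)c1ccccc1
Why: α-Chlorination of an enone by the addition–elimination path known from the iodine/pyridine α-iodination: pyridine adds at C11, the enolate is chlorinated at C10, and pyridinium is lost. The isolated alkyne is far less reactive towards the chlorine source than a Z olefin would be; the C12 descriptor changes by priority only.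

Step 14
Reactants: 20 methyl (5S,6R,7R)-5,6,7-tris(TBSO)-7-[(1S,5R)-3-chloro-5-hydroxy-5-(oct-2-yn-1-yl)-2-oxocyclopent-3-en-1-yl]heptanoate
Product: 21 methyl (5S,6R,7R)-5,6,7-tris(TBSO)-7-[(1S,5R)-3-chloro-5-hydroxy-5-[(2Z)-oct-2-en-1-yl]-2-oxocyclopent-3-en-1-yl]heptanoate
Conditions: H2 (1 atm), 5% Pd/CaCO3 poisoned with Pb(OAc)2, quinoline, EtOAc, rt
Reagents that add atoms: none
Why: Lindlar-type semihydrogenation delivers both hydrogens to one face of the alkyne and gives the Z olefin. The poisoned catalyst binds the alkyne much more strongly than the trisubstituted, electron-poor chloroenone, which should therefore survive.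

Step 15
Reactants: 21 methyl (5S,6R,7R)-5,6,7-tris(TBSO)-7-[(1S,5R)-3-chloro-5-hydroxy-5-[(2Z)-oct-2-en-1-yl]-2-oxocyclopent-3-en-1-yl]heptanoate
Product: 22 methyl (5S,6R,7R)-7-[(1S,5R)-3-chloro-5-hydroxy-5-[(2Z)-oct-2-en-1-yl]-2-oxocyclopent-3-en-1-yl]-5,6,7-trihydroxyheptanoate
Conditions: HF·pyridine, pyridine, THF, 0 °C → rt
Reagents that add atoms: none
Why: Fluoride-assisted desilylation under buffered, weakly acidic conditions avoids the retro-aldol and E1cB pathways that basic fluoride would open at C7–C8. The triol is taken on without delay to limit lactonisation of the C5 hydroxyl onto the ester.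

Step 16
Reactants: 22 methyl (5S,6R,7R)-7-[(1S,5R)-3-chloro-5-hydroxy-5-[(2Z)-oct-2-en-1-yl]-2-oxocyclopent-3-en-1-yl]-5,6,7-trihydroxyheptanoate
Product: 23 methyl (5S,6R,7R)-5,6,7-tris(acetyloxy)-7-[(1S,5R)-3-chloro-5-hydroxy-5-[(2Z)-oct-2-en-1-yl]-2-oxocyclopent-3-en-1-yl]heptanoate (target)
Conditions: Ac2O, pyridine, CH2Cl2, 0 °C
Reagents that add atoms: acetic anhydride, CC(=O)OC(C)=O
Why: Acetylation with Ac2O/pyridine esterifies the three secondary hydroxyls and leaves the hindered tertiary C12 hydroxyl. No acyl-transfer catalyst or stronger base is used, and the temperature is kept low, so that the C7 acetate is not eliminated across C7–C8.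

## Compound list

1 | D-xylose | O=C[C@H](O)[C@@H](O)[C@H](O)CO | starting material
2 | D-xylose diethyl dithioacetal | CCSC(SCC)[C@H](O)[C@@H](O)[C@H](O)CO | intermediate
3 | 2,3,4,5-tetrakis-O-TBS-D-xylose diethyl dithioacetal | CCSC(SCC)[C@H](O[Si](C)(C)C(C)(C)C)[C@@H](O[Si](C)(C)C(C)(C)C)[C@H](O[Si](C)(C)C(C)(C)C)CO[Si](C)(C)C(C)(C)C | intermediate
4 | 2,3,4,5-tetrakis-O-TBS-aldehydo-D-xylose | O=C[C@H](O[Si](C)(C)C(C)(C)C)[C@@H](O[Si](C)(C)C(C)(C)C)[C@H](O[Si](C)(C)C(C)(C)C)CO[Si](C)(C)C(C)(C)C | intermediate
5 | (2-carboxyethyl)triphenylphosphonium bromide | OC(=O)CC[P+](c1ccccc1)(c1ccccc1)c1ccccc1.[Br-] | starting material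
6 | sodium 3-(triphenylphosphoranylidene)propanoate (ylide) | [Na+].[O-]C(=O)CC=P(c1ccccc1)(c1ccccc1)c1ccccc1 | intermediate (not isolated)
7 | (3Z,5S,6R,7R)-5,6,7,8-tetrakis(TBSO)oct-3-enoic acid | OC(=O)C/C=C\[C@H](O[Si](C)(C)C(C)(C)C)[C@@H](O[Si](C)(C)C(C)(C)C)[C@H](O[Si](C)(C)C(C)(C)C)CO[Si](C)(C)C(C)(C)C | intermediate
8 | methyl (3Z,5S,6R,7R)-5,6,7,8-tetrakis(TBSO)oct-3-enoate | COC(=O)C/C=C\[C@H](O[Si](C)(C)C(C)(C)C)[C@@H](O[Si](C)(C)C(C)(C)C)[C@H](O[Si](C)(C)C(C)(C)C)CO[Si](C)(C)C(C)(C)C | intermediate
9 | methyl (5S,6R,7R)-5,6,7,8-tetrakis(TBSO)octanoate | COC(=O)CCC[C@H](O[Si](C)(C)C(C)(C)C)[C@@H](O[Si](C)(C)C(C)(C)C)[C@H](O[Si](C)(C)C(C)(C)C)CO[Si](C)(C)C(C)(C)C | intermediate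
10 | methyl (5S,6R,7R)-8-hydroxy-5,6,7-tris(TBSO)octanoate | COC(=O)CCC[C@H](O[Si](C)(C)C(C)(C)C)[C@@H](O[Si](C)(C)C(C)(C)C)[C@H](O[Si](C)(C)C(C)(C)C)CO | intermediate
11 | methyl (5S,6R,7S)-8-oxo-5,6,7-tris(TBSO)octanoate | COC(=O)CCC[C@H](O[Si](C)(C)C(C)(C)C)[C@@H](O[Si](C)(C)C(C)(C)C)[C@H](O[Si](C)(C)C(C)(C)C)C=O | intermediate
12 | furan | c1ccoc1 | starting material
13 | 2-lithiofuran | [Li]c1ccco1 | intermediate (not isolated)
14 | methyl (5S,6R,7R)-8-(furan-2-yl)-8-hydroxy-5,6,7-tris(TBSO)octanoate, both C8 epimers | COC(=O)CCC[C@H](O[Si](C)(C)C(C)(C)C)[C@@H](O[Si](C)(C)C(C)(C)C)[C@H](O[Si](C)(C)C(C)(C)C)C(O)c1ccco1 | intermediate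
15 | methyl (5S,6R,7R)-5,6,7-tris(TBSO)-7-[(1S,2S)-2-hydroxy-5-oxocyclopent-3-en-1-yl]heptanoate | O=C1C=C[C@H](O)[C@H]1[C@@H](O[Si](C)(C)C(C)(C)C)[C@H](O[Si](C)(C)C(C)(C)C)[C@H](CCCC(=O)OC)O[Si](C)(C)C(C)(C)C | intermediate
16 | 1-bromooct-2-yne | CCCCCC#CCBr | starting material
17 | bromo(octa-1,2-dien-3-yl)zinc | CCCCCC(=C=C)[Zn]Br | intermediate (not isolated)
18 | methyl (5S,6R,7R)-5,6,7-tris(TBSO)-7-[(1S,2S,5S)-2,5-dihydroxy-5-(oct-2-yn-1-yl)cyclopent-3-en-1-yl]heptanoate | CCCCCC#CC[C@]1(O)C=C[C@H](O)[C@H]1[C@@H](O[Si](C)(C)C(C)(C)C)[C@H](O[Si](C)(C)C(C)(C)C)[C@H](CCCC(=O)OC)O[Si](C)(C)C(C)(C)C | intermediate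
19 | methyl (5S,6R,7R)-5,6,7-tris(TBSO)-7-[(1S,5S)-5-hydroxy-5-(oct-2-yn-1-yl)-2-oxocyclopent-3-en-1-yl]heptanoate | CCCCCC#CC[C@]1(O)C=CC(=O)[C@H]1[C@@H](O[Si](C)(C)C(C)(C)C)[C@H](O[Si](C)(C)C(C)(C)C)[C@H](CCCC(=O)OC)O[Si](C)(C)C(C)(C)C | intermediate
20 | methyl (5S,6R,7R)-5,6,7-tris(TBSO)-7-[(1S,5R)-3-chloro-5-hydroxy-5-(oct-2-yn-1-yl)-2-oxocyclopent-3-en-1-yl]heptanoate | CCCCCC#CC[C@]1(O)C=C(Cl)C(=O)[C@H]1[C@@H](O[Si](C)(C)C(C)(C)C)[C@H](O[Si](C)(C)C(C)(C)C)[C@H](CCCC(=O)OC)O[Si](C)(C)C(C)(C)C | intermediate
21 | methyl (5S,6R,7R)-5,6,7-tris(TBSO)-7-[(1S,5R)-3-chloro-5-hydroxy-5-[(2Z)-oct-2-en-1-yl]-2-oxocyclopent-3-en-1-yl]heptanoate | CCCCC/C=C\C[C@]1(O)C=C(Cl)C(=O)[C@H]1[C@@H](O[Si](C)(C)C(C)(C)C)[C@H](O[Si](C)(C)C(C)(C)C)[C@H](CCCC(=O)OC)O[Si](C)(C)C(C)(C)C | intermediate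
22 | methyl (5S,6R,7R)-7-[(1S,5R)-3-chloro-5-hydroxy-5-[(2Z)-oct-2-en-1-yl]-2-oxocyclopent-3-en-1-yl]-5,6,7-trihydroxyheptanoate | CCCCC/C=C\C[C@]1(O)C=C(Cl)C(=O)[C@H]1[C@@H](O)[C@H](O)[C@H](CCCC(=O)OC)O | intermediate
23 | methyl (5S,6R,7R)-5,6,7-tris(acetyloxy)-7-[(1S,5R)-3-chloro-5-hydroxy-5-[(2Z)-oct-2-en-1-yl]-2-oxocyclopent-3-en-1-yl]heptanoate | CCCCC/C=C\C[C@]1(O)C=C(Cl)C(=O)[C@H]1[C@@H](OC(C)=O)[C@H](OC(C)=O)[C@H](CCCC(=O)OC)OC(C)=O | target

## Step count and least certain steps

Total: 16 steps. Longest linear sequence: 16 steps, from D-xylose **1** to **23**.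

**Step 10 (key step).** The inductive pull of the C7 silyloxy group may slow ionisation at C8. Prolonged heating could then bring loss of silyl groups, a 1,2-hydride shift from C7 in the cation, or isomerisation of the product to the 2-substituted 4-hydroxycyclopentenone. Independently, the conrotation may show poor facial selectivity at C8, since the C7 control rests on a model. The fallback closes the ring by aldol addition instead of electrocyclisation. It sets out from **14**: phenyl chlorothionoformate and pyridine give the O-phenyl thionocarbonate F1, and Bu3SnH/AIBN (Barton–McCombie deoxygenation) removes the C8 oxygen to give the 2-alkylfuran F2. NBS in NaHCO3-buffered aqueous acetone opens the furan to the (Z)-4-oxo-2-enal F3. Intramolecular aldol addition of the C8 methylene to the C9 aldehyde at about pH 7 then gives the trans-4-hydroxy-5-alkylcyclopentenone and comes back to the route at **15**. C8 would in that case be set under aldol control by C7, and the epimers would be separated at **15**.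

**Step 11.** The propargyl form of the zinc reagent can react by SE2′ to give the allenyl carbinol. Face selectivity at C12 may be eroded by the C9 alkoxide, and enolisation towards C8 could epimerise that centre. The fallback avoids an ambident nucleophile. It sets out from **15**: allyl bromide and Zn give the allyl carbinol F4 (same facial argument). Dess–Martin oxidation gives the allyl enone F5, and PhICl2/pyridine gives the allyl chloroenone F6. Z-selective cross-metathesis with hept-1-ene, using the Z-selective Grubbs catalyst (the cyclometalated N-adamantyl carbene ruthenium nitrate complex), then builds the (Z)-oct-2-enyl chain and comes back to the route at **21**; the trisubstituted chloroenone olefin is not expected to take part.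

**Step 13.** Chlorine may add to the alkyne, and pyridine may trigger loss of the C7 silyloxy group from the enolisable C8 position. The fallback replaces electrophilic chlorine by chloride. It sets out from **19**: t-BuOOH/DBU gives the 10,11-epoxy ketone F7 by nucleophilic epoxidation, which touches only the enone. Brief treatment with HCl in CHCl3 at 0 °C opens the epoxide at C10 and dehydrates the chlorohydrin, coming back to the route at **20**.

**Step 14.** Over-reduction of the ring olefin, hydrogenolysis of the C–Cl bond, or stalling through catalyst poisoning by the chloroenone are possible. The fallback moves the hydrogenation to a stage without chloroenone. It sets out from **18**: the same poisoned Pd/CaCO3 catalyst gives the Z-octenyl diol F8, Dess–Martin oxidation gives the Z-octenyl enone F9, and t-BuOOH/DBU gives the epoxy ketone F10 without touching the isolated Z olefin. HCl then converts F10 to the chloroenone and comes back to the route at **21**.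

**Step 15.** Three contiguous secondary silyl ethers may cleave only under forcing conditions. Under these the C5 hydroxyl can lactonise onto the ester, the freed hydroxyls can add to the electrophilic chloroenone or its ketone, and the tertiary allylic alcohol may ionise. The fallback makes the silyl-to-acetyl exchange on the sturdier plain enone. It sets out from **19**: HF·pyridine gives the alkynyl enone triol F11, and Ac2O/pyridine gives the triacetate F12. PhICl2/pyridine then gives the chloroenone triacetate F13, and semihydrogenation over Pd/CaCO3 poisoned with Pb(OAc)2 comes back to the route at **23**.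

## Further compounds

F1 | step 10 | O-phenyl thionocarbonate of 14 at the C8 oxygen | COC(=O)CCC[C@H](O[Si](C)(C)C(C)(C)C)[C@@H](O[Si](C)(C)C(C)(C)C)[C@H](O[Si](C)(C)C(C)(C)C)C(OC(=S)Oc1ccccc1)c1ccco1
F2 | step 10 | methyl (5S,6R,7R)-8-(furan-2-yl)-5,6,7-tris(TBSO)octanoate (2-alkylfuran) | COC(=O)CCC[C@H](O[Si](C)(C)C(C)(C)C)[C@@H](O[Si](C)(C)C(C)(C)C)[C@H](O[Si](C)(C)C(C)(C)C)Cc1ccco1
F3 | step 10 | methyl (5S,6R,7R,10Z)-9,12-dioxo-5,6,7-tris(TBSO)dodec-10-enoate ((Z)-4-oxo-2-enal) | COC(=O)CCC[C@H](O[Si](C)(C)C(C)(C)C)[C@@H](O[Si](C)(C)C(C)(C)C)[C@H](O[Si](C)(C)C(C)(C)C)CC(=O)/C=C\C=O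
F4 | step 11 | allyl analogue of 18 (allyl in place of oct-2-ynyl at C12, C9 and C12 hydroxyls free) | C=CC[C@]1(O)C=C[C@H](O)[C@H]1[C@@H](O[Si](C)(C)C(C)(C)C)[C@H](O[Si](C)(C)C(C)(C)C)[C@H](CCCC(=O)OC)O[Si](C)(C)C(C)(C)C
F5 | step 11 | allyl analogue of 19 (C9 enone, allyl at C12) | C=CC[C@]1(O)C=CC(=O)[C@H]1[C@@H](O[Si](C)(C)C(C)(C)C)[C@H](O[Si](C)(C)C(C)(C)C)[C@H](CCCC(=O)OC)O[Si](C)(C)C(C)(C)C
F6 | step 11 | allyl analogue of 20 (2-chloroenone, allyl at C12) | C=CC[C@]1(O)C=C(Cl)C(=O)[C@H]1[C@@H](O[Si](C)(C)C(C)(C)C)[C@H](O[Si](C)(C)C(C)(C)C)[C@H](CCCC(=O)OC)O[Si](C)(C)C(C)(C)C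
F7 | step 13 | 10,11-epoxide of 19 (either epoxide face) | CCCCCC#CC[C@]1(O)C2OC2C(=O)[C@H]1[C@@H](O[Si](C)(C)C(C)(C)C)[C@H](O[Si](C)(C)C(C)(C)C)[C@H](CCCC(=O)OC)O[Si](C)(C)C(C)(C)C
F8 | step 14 | (Z)-oct-2-enyl analogue of diol 18 | CCCCC/C=C\C[C@]1(O)C=C[C@H](O)[C@H]1[C@@H](O[Si](C)(C)C(C)(C)C)[C@H](O[Si](C)(C)C(C)(C)C)[C@H](CCCC(=O)OC)O[Si](C)(C)C(C)(C)C
F9 | step 14 | (Z)-oct-2-enyl analogue of enone 19 | CCCCC/C=C\C[C@]1(O)C=CC(=O)[C@H]1[C@@H](O[Si](C)(C)C(C)(C)C)[C@H](O[Si](C)(C)C(C)(C)C)[C@H](CCCC(=O)OC)O[Si](C)(C)C(C)(C)C
F10 | step 14 | 10,11-epoxide of F9 (either epoxide face) | CCCCC/C=C\C[C@]1(O)C2OC2C(=O)[C@H]1[C@@H](O[Si](C)(C)C(C)(C)C)[C@H](O[Si](C)(C)C(C)(C)C)[C@H](CCCC(=O)OC)O[Si](C)(C)C(C)(C)C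
F11 | step 15 | 5,6,7-triol of enone 19 (oct-2-ynyl at C12) | CCCCCC#CC[C@]1(O)C=CC(=O)[C@H]1[C@@H](O)[C@H](O)[C@H](CCCC(=O)OC)O
F12 | step 15 | 5,6,7-triacetate of F11 | CCCCCC#CC[C@]1(O)C=CC(=O)[C@H]1[C@@H](OC(C)=O)[C@H](OC(C)=O)[C@H](CCCC(=O)OC)OC(C)=O
F13 | step 15 | 10-chloro derivative of F12 (14,15-didehydro analogue of 23) | CCCCCC#CC[C@]1(O)C=C(Cl)C(=O)[C@H]1[C@@H](OC(C)=O)[C@H](OC(C)=O)[C@H](CCCC(=O)OC)OC(C)=O
A1 | alternative 1 | cyclopent-2-enylacetic acid with C9 silyloxy and oct-2-ynyl on the C11=C12 alkene | OC(=O)C[C@@H]1[C@H](O[Si](C)(C)C(C)(C)C)CC=C1CC#CCCCCC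
A2 | alternative 1 | cis-fused iodolactone | CCCCCC#CC[C@@]12OC(=O)C[C@@H]1[C@H](O[Si](C)(C)C(C)(C)C)C[C@H]2I
A3 | alternative 2 | siloxycyclobutene (trimethylsilyl enol ether, C12 p-methoxybenzyl ether) | CCCCC/C=C\C[C@]1(OCc2ccc(OC)cc2)C=C(O[Si](C)(C)C)[C@H]1[C@@H](O[Si](C)(C)C(C)(C)C)[C@H](O[Si](C)(C)C(C)(C)C)[C@H](CCCC(=O)OC)O[Si](C)(C)C(C)(C)C
A4 | alternative 2 | protected 2-chlorocyclopent-2-enone with the full skeleton | CCCCC/C=C\C[C@]1(OCc2ccc(OC)cc2)C=C(Cl)C(=O)[C@H]1[C@@H](O[Si](C)(C)C(C)(C)C)[C@H](O[Si](C)(C)C(C)(C)C)[C@H](CCCC(=O)OC)O[Si](C)(C)C(C)(C)C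
A5 | alternative 3 | 4-alkynal with C9 aldehyde and trimethylsilyl-capped C10≡C11 alkyne | CCCCCC#CC[C@](O[Si](CC)(CC)CC)(C#C[Si](C)(C)C)[C@@H](C=O)[C@@H](O[Si](C)(C)C(C)(C)C)[C@H](O[Si](C)(C)C(C)(C)C)[C@H](CCCC(=O)OC)O[Si](C)(C)C(C)(C)C
A6 | alternative 3 | 2-(trimethylsilyl)cyclopent-2-enone | CCCCCC#CC[C@]1(O[Si](CC)(CC)CC)C=C([Si](C)(C)C)C(=O)[C@H]1[C@@H](O[Si](C)(C)C(C)(C)C)[C@H](O[Si](C)(C)C(C)(C)C)[C@H](CCCC(=O)OC)O[Si](C)(C)C(C)(C)C
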